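**Retrosynthetic overview**
- The target is a (2R,3R)-trans-dihydroflavonol. Rings A and B are bought. Ring C is the only ring made, and it is closed two steps before the end.
- Feature used: in ring C the carbinol C3 and the ketone C4 are adjacent carbonyl-level carbons. C2 carries ring B and the ring oxygen O1, so C2–H is configurationally labile only while C3 is still a formyl group.
- Key disconnection C3–C4: a chiral carbene reverses the polarity of the ring-A aldehyde (C4), which then adds to the side-chain aldehyde (C3) of a racemic, racemising dialdehyde. This sets C2 and C3 together.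
- Disconnection O1–C2: the dialdehyde comes from a salicylaldehyde and an alpha-bromo homovanillate by Williamson etherification, followed by reduction to the diol and double oxidation.
- Ring A: 3,5-dimethoxyphenol is lithiated between its methoxyls behind a blocking OTIPS group, prenylated, and ortho-formylated at one of two equivalent sites. The C5 methyl ether and the 4'-silyl ether are removed last.

Key step: step 10

Assumption: the sense of induction of the aminoindanol triazolium salt in this new closure cannot be derived from related reactions. The (5aR,10bS) salt is written, and its commercial antipode is used if the (2S,3S) series turns out to be favoured.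

**Route**

Step 1
Reactants: 1 3,5-dimethoxyphenol
Product: 2 (3,5-dimethoxyphenoxy)triisopropylsilane
Conditions: TIPSCl, imidazole, DMF, rt
Reagents that add atoms: triisopropylsilyl chloride, CC(C)[Si](Cl)(C(C)C)C(C)C
Why: Standard phenol silylation; the bulky, non-coordinating OTIPS group is chosen because it shields its own ortho positions and does not direct lithiation in step 2.

Step 2
Reactants: 2 (3,5-dimethoxyphenoxy)triisopropylsilane; 3 prenyl bromide (1-bromo-3-methylbut-2-ene)
Product: 5 [3,5-dimethoxy-4-(3-methylbut-2-enyl)phenoxy]triisopropylsilane, via aryllithium 4 (not isolated)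
Conditions: n-BuLi, THF, 0 °C to rt; then 3, −78 °C to rt
Reagents that add atoms: n-butyllithium, [Li]CCCC (lithium of 4 only)
Why: Directed ortho-metalation, in which the two methoxy groups jointly direct n-BuLi to the carbon between them, followed by SN2 alkylation of the aryllithium at the primary carbon of prenyl bromide.

Step 3
Reactants: 5 [3,5-dimethoxy-4-(3-methylbut-2-enyl)phenoxy]triisopropylsilane
Product: 6 3,5-dimethoxy-4-(3-methylbut-2-enyl)phenol
Conditions: TBAF, AcOH, THF, 0 °C
Reagents that add atoms: none
Why: Fluoride-induced cleavage of an aryl silyl ether, which leaves the methyl ethers and the alkene untouched.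

Step 4
Reactants: 6 3,5-dimethoxy-4-(3-methylbut-2-enyl)phenol
Product: 7 2-hydroxy-4,6-dimethoxy-5-(3-methylbut-2-enyl)benzaldehyde
Conditions: MgCl2, Et3N, (CH2O)n, MeCN, reflux; dilute HCl work-up
Reagents that add atoms: paraformaldehyde (reacts as formaldehyde), C=O
Why: Casnati–Skattebøl ortho-formylation, in which the magnesium phenoxide delivers formaldehyde only ortho to oxygen; the two ortho sites are equivalent by symmetry, so one aldehyde results, and the non-acidic medium spares the prenyl group.

Step 5
Reactants: 8 ethyl homovanillate (ethyl 2-(4-hydroxy-3-methoxyphenyl)acetate)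
Product: 9 ethyl 2-[4-(tert-butyldimethylsilyloxy)-3-methoxyphenyl]acetate
Conditions: TBSCl, imidazole, CH2Cl2, rt
Reagents that add atoms: tert-butyldimethylsilyl chloride, CC(C)(C)[Si](C)(C)Cl
Why: Standard phenol silylation; the silyl ether later prevents a 4'-phenoxide from expelling the benzylic C2–O bond as a quinone methide.

Step 6
Reactants: 9 ethyl 2-[4-(tert-butyldimethylsilyloxy)-3-methoxyphenyl]acetate
Product: 11 racemic ethyl 2-bromo-2-[4-(tert-butyldimethylsilyloxy)-3-methoxyphenyl]acetate, via lithium enolate 10 (not isolated)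
Conditions: LiHMDS, THF, −78 °C; then cannulated into NBS, THF, −78 °C; used crude
Reagents that add atoms: N-bromosuccinimide, O=C1CCC(=O)N1Br; lithium hexamethyldisilazide, [Li]N([Si](C)(C)C)[Si](C)(C)C (lithium of 10 only)
Why: Electrophilic bromination of a preformed ester enolate places bromine only at the alpha carbon and avoids ring bromination of this electron-rich arene; the new centre is racemic by design.

Step 7
Reactants: 7 2-hydroxy-4,6-dimethoxy-5-(3-methylbut-2-enyl)benzaldehyde; 11 racemic ethyl 2-bromo-2-[4-(tert-butyldimethylsilyloxy)-3-methoxyphenyl]acetate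
Product: 12 racemic ethyl 2-[2-formyl-3,5-dimethoxy-4-(3-methylbut-2-enyl)phenoxy]-2-[4-(tert-butyldimethylsilyloxy)-3-methoxyphenyl]acetate
Conditions: K2CO3, dry acetone, rt
Reagents that add atoms: none
Why: Williamson etherification of a salicylaldehyde with an alpha-bromo arylacetate; dry carbonate at room temperature should stop before aldol closure to a dihydrobenzofuran and keep the aryl silyl ether, and C2 stays racemic on purpose.

Step 8
Reactants: 12 racemic ethyl 2-[2-formyl-3,5-dimethoxy-4-(3-methylbut-2-enyl)phenoxy]-2-[4-(tert-butyldimethylsilyloxy)-3-methoxyphenyl]acetate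
Product: 13 racemic 2-[2-(hydroxymethyl)-3,5-dimethoxy-4-(3-methylbut-2-enyl)phenoxy]-2-[4-(tert-butyldimethylsilyloxy)-3-methoxyphenyl]ethanol
Conditions: DIBAL-H (4 equiv), CH2Cl2, −78 to 0 °C; Rochelle salt
Reagents that add atoms: none
Why: Exhaustive hydride reduction of the aldehyde and the ester with a reagent that tolerates aryl silyl ethers, with a non-acidic work-up that protects the acid-labile trialkoxybenzyl alcohol.

Step 9
Reactants: 13 racemic 2-[2-(hydroxymethyl)-3,5-dimethoxy-4-(3-methylbut-2-enyl)phenoxy]-2-[4-(tert-butyldimethylsilyloxy)-3-methoxyphenyl]ethanol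
Product: 14 racemic 2-[1-(3-methoxy-4-(tert-butyldimethylsilyloxy)phenyl)-2-oxoethoxy]-4,6-dimethoxy-5-(3-methylbut-2-enyl)benzaldehyde
Conditions: Dess–Martin periodinane (2.5 equiv), NaHCO3, CH2Cl2, 0 °C to rt; short pad of Et3N-washed silica, used at once
Reagents that add atoms: none
Why: Buffered Dess–Martin oxidation of both primary alcohols without added strong base; the electron-rich benzylic alcohol should react first, which keeps lactol formation and over-oxidation low.

Step 10
Reactants: 14 racemic 2-[1-(3-methoxy-4-(tert-butyldimethylsilyloxy)phenyl)-2-oxoethoxy]-4,6-dimethoxy-5-(3-methylbut-2-enyl)benzaldehyde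
Product: 15 (2R,3R)-2-[4-(tert-butyldimethylsilyloxy)-3-methoxyphenyl]-3-hydroxy-5,7-dimethoxy-6-(3-methylbut-2-enyl)chroman-4-one
Conditions: (5aR,10bS)-aminoindanol-derived N-pentafluorophenyl triazolium tetrafluoroborate (15 mol %), i-Pr2NEt (1.0 equiv), toluene, 4 Å MS, Ar, 0 °C
Reagents that add atoms: none
Why: Proposed new method: the triazolylidene adds to the aryl aldehyde C4, proton transfer gives the Breslow enaminol, this acyl-anion equivalent attacks the side-chain aldehyde C3 in a 6-exo-trig closure of ring C, and collapse of the adduct releases the carbene and the C4 ketone. The closest known reaction types are the carbene-catalysed intramolecular crossed benzoin of 2-(2-oxoalkoxy)benzaldehydes to 3-hydroxychroman-4-ones, dynamic kinetic resolution of racemising ketone acceptors by intramolecular benzoin closure, and intermolecular cross-benzoins in which alpha-branched, alpha-heteroatom aldehydes serve only as acceptors; an aldehyde acceptor with a labile alpha-aryl-alpha-aryloxy centre has not been used. C2 is set by dynamic kinetic resolution, because the amine racemises 14 through its enol (C2–H is flanked by aryl, aryloxy and formyl) while the chiral enaminol closes faster on one enantiomer, with ring B equatorial in a chair-like transition state. C3 is set by the formyl face that this transition state exposes, and any cis isomer drains to the trans-diequatorial ketol by enolisation at C3, which does not touch C2. The step needs donor/acceptor selectivity, which the substrate supports because the side-chain aldehyde is alpha-branched and strongly electrophilic (slow to form its own enaminol, fast as acceptor), the C5 ether is kept as the smallest possible group next to the donor aldehyde, and the acceptor lies within six-ring reach of the aryl enaminol. Low temperature, a weak base and a short reaction time keep the closure under kinetic control, since a reversible benzoin would erode the enantiomeric purity, and they hold back two drains, namely expulsion of the ring-A aryloxide from a side-chain enaminol and 5-exo aldol closure to a dihydrobenzofuran.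

Step 11
Reactants: 15 (2R,3R)-2-[4-(tert-butyldimethylsilyloxy)-3-methoxyphenyl]-3-hydroxy-5,7-dimethoxy-6-(3-methylbut-2-enyl)chroman-4-one
Product: 16 (2R,3R)-2-[4-(tert-butyldimethylsilyloxy)-3-methoxyphenyl]-3,5-dihydroxy-7-methoxy-6-(3-methylbut-2-enyl)chroman-4-one
Conditions: MgI2·OEt2 (3 equiv), THF, 50–60 °C; aqueous work-up
Reagents that add atoms: none
Why: Chelation-assisted ether cleavage, established for 5-methoxy prenylflavanones, in which Mg(II) held between C4=O and the C5 methoxy oxygen exposes only that methyl group to SN2 attack by iodide; the aprotic medium spares the prenyl group, and the 4'-silyl ether blocks quinone-methide opening at C2.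

Step 12
Reactants: 16 (2R,3R)-2-[4-(tert-butyldimethylsilyloxy)-3-methoxyphenyl]-3,5-dihydroxy-7-methoxy-6-(3-methylbut-2-enyl)chroman-4-one
Product: 17 (2R,3R)-3,5-dihydroxy-2-(4-hydroxy-3-methoxyphenyl)-7-methoxy-6-(3-methylbut-2-enyl)chroman-4-one (CNP0164735.1)
Conditions: TBAF, AcOH (1:1), THF, 0 °C
Reagents that add atoms: none
Why: Buffered fluoride desilylation of the aryl silyl ether under near-neutral conditions, so that neither C2 (by ring opening) nor C3 (by enolisation) should epimerise.

**Compound list**
1 | 3,5-dimethoxyphenol | COc1cc(O)cc(OC)c1 | starting material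
2 | (3,5-dimethoxyphenoxy)triisopropylsilane | COc1cc(O[Si](C(C)C)(C(C)C)C(C)C)cc(OC)c1 | intermediate
3 | prenyl bromide | CC(C)=CCBr | starting material
4 | 2,6-dimethoxy-4-(triisopropylsilyloxy)phenyllithium (not isolated) | [Li]c1c(OC)cc(O[Si](C(C)C)(C(C)C)C(C)C)cc1OC | intermediate
5 | [3,5-dimethoxy-4-(3-methylbut-2-enyl)phenoxy]triisopropylsilane | COc1cc(O[Si](C(C)C)(C(C)C)C(C)C)cc(OC)c1CC=C(C)C | intermediate
6 | 3,5-dimethoxy-4-(3-methylbut-2-enyl)phenol | COc1cc(O)cc(OC)c1CC=C(C)C | intermediate
7 | 2-hydroxy-4,6-dimethoxy-5-(3-methylbut-2-enyl)benzaldehyde | O=Cc1c(O)cc(OC)c(CC=C(C)C)c1OC | intermediate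
8 | ethyl homovanillate | CCOC(=O)Cc1ccc(O)c(OC)c1 | starting material
9 | ethyl 2-[4-(tert-butyldimethylsilyloxy)-3-methoxyphenyl]acetate | CCOC(=O)Cc1ccc(O[Si](C)(C)C(C)(C)C)c(OC)c1 | intermediate
10 | lithium enolate of 9 (not isolated) | CCOC(O[Li])=Cc1ccc(O[Si](C)(C)C(C)(C)C)c(OC)c1 | intermediate
11 | racemic ethyl 2-bromo-2-[4-(tert-butyldimethylsilyloxy)-3-methoxyphenyl]acetate | CCOC(=O)C(Br)c1ccc(O[Si](C)(C)C(C)(C)C)c(OC)c1 | intermediate
12 | racemic ethyl 2-[2-formyl-3,5-dimethoxy-4-(3-methylbut-2-enyl)phenoxy]-2-[4-(tert-butyldimethylsilyloxy)-3-methoxyphenyl]acetate | CCOC(=O)C(Oc1cc(OC)c(CC=C(C)C)c(OC)c1C=O)c1ccc(O[Si](C)(C)C(C)(C)C)c(OC)c1 | intermediate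
13 | racemic 2-[2-(hydroxymethyl)-3,5-dimethoxy-4-(3-methylbut-2-enyl)phenoxy]-2-[4-(tert-butyldimethylsilyloxy)-3-methoxyphenyl]ethanol | OCC(Oc1cc(OC)c(CC=C(C)C)c(OC)c1CO)c1ccc(O[Si](C)(C)C(C)(C)C)c(OC)c1 | intermediate
14 | racemic 2-[1-(3-methoxy-4-(tert-butyldimethylsilyloxy)phenyl)-2-oxoethoxy]-4,6-dimethoxy-5-(3-methylbut-2-enyl)benzaldehyde | O=Cc1c(OC(C=O)c2ccc(O[Si](C)(C)C(C)(C)C)c(OC)c2)cc(OC)c(CC=C(C)C)c1OC | intermediate
15 | (2R,3R)-2-[4-(tert-butyldimethylsilyloxy)-3-methoxyphenyl]-3-hydroxy-5,7-dimethoxy-6-(3-methylbut-2-enyl)chroman-4-one | COc1cc([C@H]2Oc3cc(OC)c(CC=C(C)C)c(OC)c3C(=O)[C@@H]2O)ccc1O[Si](C)(C)C(C)(C)C | intermediate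
16 | (2R,3R)-2-[4-(tert-butyldimethylsilyloxy)-3-methoxyphenyl]-3,5-dihydroxy-7-methoxy-6-(3-methylbut-2-enyl)chroman-4-one | COc1cc([C@H]2Oc3cc(OC)c(CC=C(C)C)c(O)c3C(=O)[C@@H]2O)ccc1O[Si](C)(C)C(C)(C)C | intermediate
17 | (2R,3R)-3,5-dihydroxy-2-(4-hydroxy-3-methoxyphenyl)-7-methoxy-6-(3-methylbut-2-enyl)chroman-4-one | COc1cc([C@H]2Oc3cc(OC)c(CC=C(C)C)c(O)c3C(=O)[C@@H]2O)ccc1O | target

**Step count**
- Total step count: 12
- Longest linear sequence: 10 (steps 1–4 and 7–12)

**Steps most likely to fail**

**Step 10 (bears the label).**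
- What may go wrong:
  - The carbene may engage the side-chain aldehyde instead of the hindered, electron-rich aryl aldehyde. This would lead to loss of the ring-A aryloxide with internal redox esterification, or to a ketol with reversed regiochemistry.
  - Racemisation of C2 may be slower than closure, so that the process collapses to a plain kinetic resolution.
  - The enolate may close by aldol addition onto the aryl aldehyde.
- Fallback (known chemistry, closing O1–C2 on an enantioenriched chalcone epoxide). It sets out from 7 and returns at 15.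
  - The phenol of 7 is protected (MOMCl, i-Pr2NEt, CH2Cl2) as 2-(methoxymethoxy)-4,6-dimethoxy-5-prenylbenzaldehyde F1.
  - Methylmagnesium bromide gives 1-[2-(methoxymethoxy)-4,6-dimethoxy-5-prenylphenyl]ethanol F2.
  - Buffered Dess–Martin oxidation gives 1-[2-(methoxymethoxy)-4,6-dimethoxy-5-prenylphenyl]ethanone F3.
  - Claisen–Schmidt condensation with commercial 3-methoxy-4-(methoxymethoxy)benzaldehyde (KOH, EtOH, rt) gives the (E)-bis-MOM chalcone F4.
  - Juliá–Colonna epoxidation (poly-L-leucine, urea–H2O2, DBU, THF) is a nucleophilic epoxidation that leaves the prenyl alkene alone. It should give the (alphaR,betaS)-chalcone epoxide F5.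
  - Methanolic HCl removes both acetals. The freed 2'-phenol opens the epoxide at the benzylic carbon with inversion, giving (2R,3R)-3-hydroxy-2-(4-hydroxy-3-methoxyphenyl)-5,7-dimethoxy-6-prenylchroman-4-one F6.
  - The phenol of F6 alone is silylated (TBSCl, 1 equiv, imidazole) to reach 15.

**Step 9.**
- What may go wrong:
  - The acetic acid released may ionise the very electron-rich benzylic alcohol.
  - A half-oxidised hydroxy aldehyde may close to a seven-membered lactol that is oxidised on to the lactone.
  - The dialdehyde may enolise, undergo aldol closure or autoxidise during isolation.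
- Fallback (no diol and no oxidation). It sets out from 12 and returns at 14.
  - The aryl aldehyde of 12 is masked with trimethyl orthoformate and catalytic PPTS in methanol. This gives ethyl 2-[2-(dimethoxymethyl)-3,5-dimethoxy-4-prenylphenoxy]-2-[4-(tert-butyldimethylsilyloxy)-3-methoxyphenyl]acetate F7.
  - One equivalent of DIBAL-H in toluene at −78 °C should stop at the aluminium hemiacetal, which the alpha-aryloxy oxygen stabilises. Work-up gives 2-[2-(dimethoxymethyl)-3,5-dimethoxy-4-prenylphenoxy]-2-[4-(tert-butyldimethylsilyloxy)-3-methoxyphenyl]acetaldehyde F8.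
  - The acetal of a 2,4,6-trioxygenated benzaldehyde is hydrolysed by wet silica gel or dilute oxalic acid at 0 °C. This releases 14 without harm to the silyl ether or the prenyl group.

**Step 11.**
- What may go wrong:
  - The warm Lewis acid may be held in the C3–O/C4=O chelate, so that the ether is not cleaved.
  - It may open ring C at the benzylic C2–O1 bond or enolise the ketol, with loss of configuration.
- Fallback (ether cleavage moved ahead of ring closure, with the methyl group exchanged for an acetal). It sets out from 7 and returns at 16.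
  - MgI2·OEt2 in THF cleaves the methoxy group ortho to the formyl group of the achiral aldehyde 7. This gives 2,6-dihydroxy-4-methoxy-3-prenylbenzaldehyde F9.
  - One equivalent of K2CO3 and bromide 11 in acetone should alkylate the less hindered hydroxyl, the one next to the ring C–H. The other hydroxyl stays hydrogen-bonded to the formyl group and shielded by the prenyl group. The product is ethyl 2-[2-formyl-3-hydroxy-5-methoxy-4-prenylphenoxy]-2-[4-(tert-butyldimethylsilyloxy)-3-methoxyphenyl]acetate F10.
  - MOMCl, i-Pr2NEt and DMAP give the 3-O-methoxymethyl ether of that ester F11.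
  - The conditions of steps 8, 9 and 10 are then applied in turn. They give the MOM-protected diol F12, the MOM-protected dialdehyde F13 and (2R,3R)-2-[4-(tert-butyldimethylsilyloxy)-3-methoxyphenyl]-3-hydroxy-7-methoxy-5-(methoxymethoxy)-6-prenylchroman-4-one F14.
  - Dilute HCl in methanol at rt removes the acetal peri to the carbonyl group and gives 16.

**Further compounds**
F1 | step 10 | 2-(methoxymethoxy)-4,6-dimethoxy-5-prenylbenzaldehyde | O=Cc1c(OCOC)cc(OC)c(CC=C(C)C)c1OC
F2 | step 10 | 1-[2-(methoxymethoxy)-4,6-dimethoxy-5-prenylphenyl]ethanol (racemic) | CC(O)c1c(OCOC)cc(OC)c(CC=C(C)C)c1OC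
F3 | step 10 | 1-[2-(methoxymethoxy)-4,6-dimethoxy-5-prenylphenyl]ethanone | CC(=O)c1c(OCOC)cc(OC)c(CC=C(C)C)c1OC
F4 | step 10 | (E)-bis-MOM chalcone | COCOc1ccc(/C=C/C(=O)c2c(OCOC)cc(OC)c(CC=C(C)C)c2OC)cc1OC
F5 | step 10 | (alphaR,betaS)-chalcone epoxide | COc1cc(OCOC)c(C(=O)[C@@H]2O[C@H]2c3ccc(OCOC)c(OC)c3)c(OC)c1CC=C(C)C
F6 | step 10 | (2R,3R)-3-hydroxy-2-(4-hydroxy-3-methoxyphenyl)-5,7-dimethoxy-6-prenylchroman-4-one | COc1cc([C@H]2Oc3cc(OC)c(CC=C(C)C)c(OC)c3C(=O)[C@@H]2O)ccc1O
F7 | step 9 | ethyl 2-[2-(dimethoxymethyl)-3,5-dimethoxy-4-prenylphenoxy]-2-[4-(tert-butyldimethylsilyloxy)-3-methoxyphenyl]acetate (racemic) | CCOC(=O)C(Oc1cc(OC)c(CC=C(C)C)c(OC)c1C(OC)OC)c1ccc(O[Si](C)(C)C(C)(C)C)c(OC)c1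
F8 | step 9 | 2-[2-(dimethoxymethyl)-3,5-dimethoxy-4-prenylphenoxy]-2-[4-(tert-butyldimethylsilyloxy)-3-methoxyphenyl]acetaldehyde (racemic) | O=CC(Oc1cc(OC)c(CC=C(C)C)c(OC)c1C(OC)OC)c1ccc(O[Si](C)(C)C(C)(C)C)c(OC)c1
F9 | step 11 | 2,6-dihydroxy-4-methoxy-3-prenylbenzaldehyde | O=Cc1c(O)cc(OC)c(CC=C(C)C)c1O
F10 | step 11 | ethyl 2-[2-formyl-3-hydroxy-5-methoxy-4-prenylphenoxy]-2-[4-(tert-butyldimethylsilyloxy)-3-methoxyphenyl]acetate (racemic) | CCOC(=O)C(Oc1cc(OC)c(CC=C(C)C)c(O)c1C=O)c1ccc(O[Si](C)(C)C(C)(C)C)c(OC)c1
F11 | step 11 | 3-O-methoxymethyl ether of that ester (racemic) | CCOC(=O)C(Oc1cc(OC)c(CC=C(C)C)c(OCOC)c1C=O)c1ccc(O[Si](C)(C)C(C)(C)C)c(OC)c1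
F12 | step 11 | MOM-protected diol (racemic) | OCC(Oc1cc(OC)c(CC=C(C)C)c(OCOC)c1CO)c1ccc(O[Si](C)(C)C(C)(C)C)c(OC)c1
F13 | step 11 | MOM-protected dialdehyde (racemic) | O=Cc1c(OC(C=O)c2ccc(O[Si](C)(C)C(C)(C)C)c(OC)c2)cc(OC)c(CC=C(C)C)c1OCOC
F14 | step 11 | (2R,3R)-2-[4-(tert-butyldimethylsilyloxy)-3-methoxyphenyl]-3-hydroxy-7-methoxy-5-(methoxymethoxy)-6-prenylchroman-4-one | COc1cc([C@H]2Oc3cc(OC)c(CC=C(C)C)c(OCOC)c3C(=O)[C@@H]2O)ccc1O[Si](C)(C)C(C)(C)C
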